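All runs are simulated with constants of no real substance; noise was put on by code.

The first constant to read is the rate constant of Wednesday's run.

common to all: electrophile 10 mM

|  | nucleophile | solid base | remark | time |
|---|---|---|---|---|
| Thursday's | 17 mM | 15 mM | run made earlier |  |
| Wednesday's | 29 mM | 15 mM | run made earlier |  |
| winter | 25.0 mM | 15.0 mM |  | 2.0 min |
| dusk | 11.0 mM | 15.0 mM |  | 2.0 min |
| spring | 16.0 mM | 15.0 mM |  | 2.0 min |

- Thursday's (time / s: electrophile / %, target / %): 10.0: 32.8, 36.2; 12.0: 31.0, 39.5; 25.0: 21.2, 47.8; 40.0: 17.6, 52.6; 80.0: 12.0, 56.9
- Wednesday's (time / s: electrophile / %, target / %): 15.0: 12.7, 58.0; 30.0: 4.4, 65.9; 50.0: 1.6, 68.6; 60.0: 0.7, 68.4; 80.0: 0.4, 69.4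

(scatter of a reading: 0.5 percentage points)

- solid base is a solid; its amount is given per volume of the solution
- at the start none of the solid base is in solution
- what has gone from electrophile into another species counts as reacted, even if it can come back

* part of the electrophile that has reacted at the end, winter
* part of the electrophile that has reacted at the end, dusk
* part of the electrophile that has reacted at the end, spring
* what raising the concentration of nucleophile from its lowest to its highest value here does to the part of the electrophile that has reacted (changes below 5 percentage points count as none) (it falls / no change / it rises)

In Wednesday's flask, with nucleophile in excess, the electrophile readings at 15.0 s and 30.0 s give a pseudo-first-order k = 0.0707 s⁻¹, a half-life in that flask of 9.81 s, shorter than the 2.0 min given to the new flasks. Thursday's flask, with 17 mM of nucleophile, still holds 12.0 % electrophile at 80.0 s. The end of such a flask is therefore reckoned here by counting.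

In Wednesday's flask target is 69.7 % of what has reacted at the last reading, so the remainder stands in species not read. With that share, Thursday's target of 56.9 % stands for 81.7 % of the electrophile turned over; if Thursday's 17 mM of nucleophile is taken as used up by that reading, this cost 2.08 nucleophile per electrophile, an estimate taken here as two.

The balanced charge, two nucleophile per electrophile, is then the zero of the scale. The capacity, c(nucleophile) divided by two c(electrophile), is the part of the electrophile that the charge is reckoned to turn over at two nucleophile each, and below one it marks nucleophile as the limiting reagent. Dusk has 55.0 %, spring 80.0 % and winter 125 %.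

Of Thursday's part not turned over, a share s = 0.654 is read as free electrophile, and the remainder counts as reacted. The reacted part is then one minus s times (one minus capacity). This reckoning gives 70.6 % for dusk, 86.9 % for spring and 100 per cent for winter, whose capacity exceeds one, so the part rises with nucleophile.

The forecast gives 99.3 % for winter, 68 % for dusk and 89 % for spring, with the trend it rises, on the ground that “roughly two nucleophile are used per electrophile”.

The flasks give 99.6 % for winter, 72.5 % for dusk and 87.0 % for spring; the trend is it rises, by 27 percentage points.

    electrophile + nucleophile → acid set free + target (k = 9.20 M⁻¹ s⁻¹)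
    nucleophile + acid set free ⇌ protonated nucleophile, settled at all times (K = 6.30 × 10⁵ M⁻¹)
    acid set free + free base ⇌ salt of the base, settled at all times (K = 150 M⁻¹)
    target ⇌ isomer of the product (K = 0.430, k = 0.0810 s⁻¹)
    solid base ⇌ free base, rate k5*(cs5 - [free base]) while solid is left; crystals form when [free base] > cs5 (solubility = 3.60 mM, k = 0.0590 s⁻¹)
    electrophile ⇌ dormant form (K = 0.610, k = 1.40 s⁻¹)

In dusk at 2.00 min, free nucleophile is down to 0.557 % of its charge, and target and isomer of the product together hold 55.8 % against the capacity of 55.0 %. A neighbour of winter charged with 17 mM of electrophile has a capacity of 73.5 %, and at 2.00 min its target and isomer of the product together hold 74.2 %, with 84.0 % of its electrophile reacted.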